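The constants you need here are two, and both come from the runs beta and gamma, read as fractions of the charge.

| flask | substrate | gas phase | remark | time |
|---|---|---|---|---|
| beta | 0.050 M (fed, over 2.5 min) | 32 mM (held) | run made earlier |  |
| gamma | 0.075 M (fed, over 2.5 min) | 32 mM (held) | run made earlier |  |
| flask | 0.10 M (fed, over 2.5 min) | 32 mM (held) |  | 5.0 min |

| run | time / min | over-reaction product / % | isomer of the product / % | target / % | substrate / % | side product / % |
|---|---|---|---|---|---|---|
| beta | 1.00 | 0 | 1.7 | 2.4 | 35.3 | 1.1 |
| beta | 2.00 | 0.5 | 0.4 | 8.6 | 62.4 | 6.8 |
| beta | 3.00 | 1.9 | 2.5 | 16.3 | 64.5 | 16.0 |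
| beta | 4.00 | 1.0 | 3.6 | 18.6 | 52.5 | 23.2 |
| gamma | 0.333 | 0.6 | 1.4 | 0.7 | 12.4 | 0.7 |
| gamma | 0.667 | 1.8 | 1.3 | 2.1 | 24.2 | 2.0 |
| gamma | 1.50 | 0.9 | 0 | 4.3 | 51.5 | 4.8 |
| gamma | 4.00 | 2.9 | 2.8 | 18.7 | 54.4 | 23.5 |

(scatter of a reading: 1 percentage point)

- the earlier runs were read with a standard deviation of 1 percentage point
- at the start none of the gas phase is in solution
- percentages count the whole charge, also what has not yet gone in

* the species in which most of what was charged as substrate, at 5.0 min sits (isomer of the product / side product / substrate / over-reaction product / target)
* the largest share itself, whichever of these holds it, in percent of the substrate charged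

At 4.00 min the substrate stands at 52.5% in beta and 54.4% in gamma, on charges of 0.050 M and 0.075 M. So I treat its loss as pseudo-first-order and carry the fractions over to the flask at 0.10 M.

Take the ladder from the fastest rung. The feed lasts 2.5 min. After it, beta's substrate readings give a loss constant and a life:

k = 0.206 min⁻¹, life = 4.86 min

The feed is over sooner than that life, so in the flask the substrate first piles up and then falls.

On the next rung, the two runs at 4.00 min give the part of the lost fraction that has become side product:

s = 0.502

Holding s steady, side product draws level when the substrate fraction reaches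

a = s / (1 + s) = 33.4%

On the last rung, starting from the mean of the two runs, 53.4% at 4.00 min, the loss constant gives

crossing = 6.28 min

This crossing time is my estimate of when side product draws level with substrate. The flask is read earlier, so I expect substrate to hold most, at 43.5%.

The forecast says substrate at 45%, a little above my figure: “Substrate remains the largest share”.

The flask gives substrate at 45.0%, with side product at 29.6%. That substrate fraction first moves by 5 points at a charge of 0.284 M. Started again from the flask's own 45.0% at 5.0 min, the crossing is reckoned at 6.45 min, so this flask is read 1.45 min ahead of it.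

    gas phase ⇌ dissolved gas, rate k1*(csat - [dissolved gas]) (kL = 0.0130 s⁻¹)
    substrate + dissolved gas ⇌ target (K = 21.0 L mol⁻¹, k = 0.170 L mol⁻¹ s⁻¹)
    substrate → side product (k = 0.00200 s⁻¹)
    dissolved gas + target → over-reaction product (k = 0.0210 L mol⁻¹ s⁻¹)
    target ⇌ isomer of the product (K = 0.930, k = 0.00190 s⁻¹)

The neighbour flask, the same charge read at 20 min, lies past that crossing, so the reckoning expects more there as side product than as substrate. Computed, that neighbour flask holds 65.7% as side product and 9.21% as substrate.

The readings come from a simulation with made-up constants.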